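Ring B of the target is a cyclohexene in which the C5–C10 and C8–C9 bonds sit 1,4 to each other across C6=C7, while ring A is only the C1–C4 bridge from C10 to C5; this is the pattern an intramolecular Diels–Alder reaction leaves behind. A chiral cationic oxazaborolidine makes the (E)-enal C9=C10 of an open-chain trienal add to the (Z)-2-silyloxydiene C5=C6–C7=C8 of the same chain, giving both bonds, both rings and the C5, C9 and C10 stereocentres in one operation; C8 is corrected later by epimerisation. The precursor is a linear C12 chain with a β-methyl enal, a gem-dimethyl tether and a triisopropylsilyloxy dienoate.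

Key step: step 10

Numbering: ring and side-chain atoms carry labdane numbers (C17 = ester carbon on C8, C11 on C9, C20 = methyl on C10).

Assumption: the (S)-configured catalyst is taken to leave the C9-re/C10-si face of the boron-bound enal open (formyl C–H···O organisation); should this α-unsubstituted enal bind in the opposite sense, the (R)-catalyst is used and nothing else changes.

Step 1
Reactants: 1 5-chloropent-1-yne
Product: 3 methyl (E)-6-chloro-3-methylhex-2-enoate, via alkenylalane 2 (not isolated)
Conditions: AlMe3 (2 equiv), Cp2ZrCl2 (0.25 equiv), CH2Cl2, 0 °C → rt; then ClCO2Me, 0 °C → rt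
Reagents that add atoms: trimethylaluminium, C[Al](C)C; methyl chloroformate, COC(Cl)=O
Why: Zirconocene-catalysed Negishi carboalumination delivers methyl and aluminium syn across the terminal alkyne with aluminium at the terminus, and the alkenylalane is acylated with retention by the chloroformate, so the (E)-trisubstituted alkene (methyl cis to the ester) is fixed from the outset; a primary alkyl chloride is inert to the neutral alane.

Step 2
Reactants: 3 methyl (E)-6-chloro-3-methylhex-2-enoate
Product: 4 (E)-6-chloro-3-methylhex-2-en-1-ol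
Conditions: i-Bu2AlH (2.2 equiv), CH2Cl2, −78 → 0 °C; aq. KNaC4H4O6 (tartrate)
Reagents that add atoms: none
Why: 1,2-Reduction of the conjugated ester by i-Bu2AlH at low temperature gives the allylic alcohol without touching the alkene geometry or the alkyl chloride.

Step 3
Reactants: 4 (E)-6-chloro-3-methylhex-2-en-1-ol
Product: 5 triethyl{[(E)-6-chloro-3-methylhex-2-en-1-yl]oxy}silane
Conditions: Et3SiCl, imidazole, CH2Cl2, 0 °C
Reagents that add atoms: chlorotriethylsilane, CC[Si](Cl)(CC)CC
Why: Silyl ether formation masks the hydroxyl group as a triethylsilyl ether, which tolerates organomagnesium, amide-base and silyl triflate conditions and can later be removed by mild acid methanolysis.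

Step 4
Reactants: 5 triethyl{[(E)-6-chloro-3-methylhex-2-en-1-yl]oxy}silane; 6 mesityl oxide (4-methylpent-3-en-2-one)
Product: 8 (E)-4,4,8-trimethyl-10-(triethylsilyloxy)dec-8-en-2-one, via Grignard reagent 7 (not isolated)
Conditions: Mg, BrCH2CH2Br (cat.), THF, 60 °C; then CuBr·SMe2 (10 mol%), 6, THF, −30 → 0 °C; aq. NH4Cl
Reagents that add atoms: none
Why: Magnesium insertion into the primary chloride and copper-catalysed conjugate addition (Kharasch-type 1,4-addition) of the Grignard reagent to the β,β-disubstituted enone create the quaternary, non-stereogenic C4 together with a methyl ketone.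

Step 5
Reactants: 8 (E)-4,4,8-trimethyl-10-(triethylsilyloxy)dec-8-en-2-one; 9 methyl glyoxylate (freshly distilled monomer)
Product: 11 methyl (10E)-2-hydroxy-6,6,10-trimethyl-4-oxo-12-(triethylsilyloxy)dodec-10-enoate, via lithium enolate 10 (not isolated)
Conditions: LiN(i-Pr)2, THF, −78 °C; 9, −78 °C; AcOH quench
Reagents that add atoms: none
Why: Kinetic deprotonation by LiN(i-Pr)2 takes place at the methyl group and not at the neopentyl methylene, and the lithium enolate undergoes a directed aldol addition to the highly electrophilic glyoxylate aldehyde; the carbinol centre forms as a racemate and is erased in the next step.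

Step 6
Reactants: 11 methyl (10E)-2-hydroxy-6,6,10-trimethyl-4-oxo-12-(triethylsilyloxy)dodec-10-enoate
Product: 13 methyl (2E,10E)-6,6,10-trimethyl-4-oxo-12-(triethylsilyloxy)dodeca-2,10-dienoate, via mesylate 12 (not isolated)
Conditions: MsCl, Et3N, CH2Cl2, 0 °C → rt
Reagents that add atoms: none
Why: Mesylation of the α-hydroxy ester and E1cB elimination through the ketone enolate complete the aldol condensation and give the 4-oxo-2-enoate as the thermodynamically preferred (E)-isomer.

Step 7
Reactants: 13 methyl (2E,10E)-6,6,10-trimethyl-4-oxo-12-(triethylsilyloxy)dodeca-2,10-dienoate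
Product: 14 methyl (2E,4Z,10E)-6,6,10-trimethyl-12-(triethylsilyloxy)-4-(triisopropylsilyloxy)dodeca-2,4,10-trienoate
Conditions: i-Pr3SiOTf, Et3N, CH2Cl2, −78 → 0 °C
Reagents that add atoms: triisopropylsilyl trifluoromethanesulfonate, CC(C)[Si](OS(=O)(=O)C(F)(F)F)(C(C)C)C(C)C
Why: Soft enolisation by silyl triflate and amine can remove only the C5 protons, and the (Z)-enol ether results because the O–Si unit and not the vinyl group sits cis to the bulky quaternary C4; no aldehyde is present yet, so no dienol silyl ether of an enal can form in competition.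

Step 8
Reactants: 14 methyl (2E,4Z,10E)-6,6,10-trimethyl-12-(triethylsilyloxy)-4-(triisopropylsilyloxy)dodeca-2,4,10-trienoate
Product: 15 methyl (2E,4Z,10E)-12-hydroxy-6,6,10-trimethyl-4-(triisopropylsilyloxy)dodeca-2,4,10-trienoate
Conditions: pyridinium p-toluenesulfonate (10 mol%), MeOH/CH2Cl2, 0 °C
Reagents that add atoms: none
Why: Acid-catalysed methanolysis (selective desilylation) should cleave the unhindered primary triethylsilyl ether far faster than it protonates the ester-conjugated, neopentyl-flanked triisopropylsilyl dienol ether.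

Step 9
Reactants: 15 methyl (2E,4Z,10E)-12-hydroxy-6,6,10-trimethyl-4-(triisopropylsilyloxy)dodeca-2,4,10-trienoate
Product: 16 methyl (2E,4Z,10E)-6,6,10-trimethyl-12-oxo-4-(triisopropylsilyloxy)dodeca-2,4,10-trienoate
Conditions: MnO2 (activated, 15 equiv), CH2Cl2, rt
Reagents that add atoms: none
Why: Heterogeneous MnO2 oxidation is specific for the allylic alcohol, is neutral towards the silyl enol ether and keeps the (E)-geometry of the trisubstituted alkene, so the sensitive enal appears only in the last step before the cycloaddition.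

Step 10
Reactants: 16 methyl (2E,4Z,10E)-6,6,10-trimethyl-12-oxo-4-(triisopropylsilyloxy)dodeca-2,4,10-trienoate
Product: 17 methyl (1R,2R,4aR,8aR)-1-formyl-5,5,8a-trimethyl-4-(triisopropylsilyloxy)-1,2,4a,5,6,7,8,8a-octahydronaphthalene-2-carboxylate (trans-fused; formyl cis to the C10 methyl; ester axial and syn to the C10 methyl)
Conditions: (S)-tetrahydro-1-(2-methylphenyl)-3,3-diphenyl-1H,3H-pyrrolo[1,2-c][1,3,2]oxazaborole (20 mol%), HN(SO2CF3)2 (18 mol%), CH2Cl2 (0.02 M), −78 → −20 °C; then Et3N
Reagents that add atoms: none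
Why: The N-protonated oxazaborolidine binds the formyl oxygen of the s-trans enal and lowers its LUMO, and the 2-silyloxydiene (largest HOMO coefficient at C5) adds in a concerted but asynchronous [4+2] process in which the C5–C10 bond runs ahead of the C8–C9 bond; the closest known reactions are cationic-oxazaborolidine-catalysed Diels–Alder additions of 2-(triisopropylsilyloxy)dienes to enals and the Lewis-acid-catalysed intramolecular cycloadditions of deca-2,7,9-trienals to trans-decalins. Ring A closes in the fused mode, the four-atom tether C1–C4 joining the dienophile carbon C10 to the diene terminus C5 so that the new C5–C10 bond completes a cyclohexane annulated to ring B, and ring B is the cyclohexene formed by the cycloaddition itself, with the silyloxy group on its C6=C7 double bond. The Alder endo mode (coordinated formyl group endo, tether exo) places the outside diene substituents (C4 on C5, the ester on C8) cis to the endo groups (C11 and C20), which sets the trans ring fusion at C5/C10 and delivers C8 with its ester axial and syn to C20, while the (E)-enal geometry is carried over suprafacially into the cis relation of C11 on C9 and C20 on C10. The absolute configuration of all four centres is set by the catalyst, whose aryl group covers one face of the bound enal so that the diene reaches the C9-re/C10-si face. The step needs endo selectivity and activation of the aldehyde in preference to the ester and the enol ether: the (Z)-enol ether geometry allows only the tether-exo folding, the gem-dimethyl group at C4 favours the folded conformer, the aldehyde is the most basic carbonyl group, and the bulky triisopropylsilyl group resists cleavage by the acidic catalyst.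

Step 11
Reactants: 17 methyl (1R,2R,4aR,8aR)-1-formyl-5,5,8a-trimethyl-4-(triisopropylsilyloxy)-1,2,4a,5,6,7,8,8a-octahydronaphthalene-2-carboxylate
Product: 18 methyl (1R,2S,4aR,8aS)-1-ethenyl-5,5,8a-trimethyl-4-(triisopropylsilyloxy)-1,2,4a,5,6,7,8,8a-octahydronaphthalene-2-carboxylate
Conditions: Ph3PCH3Br, KOt-Bu, THF, 0 °C
Reagents that add atoms: methyltriphenylphosphonium bromide, C[P+](c1ccccc1)(c1ccccc1)c1ccccc1.[Br-]
Why: Wittig methylenation by the small, non-stabilised ylide converts the hindered aldehyde into the C9 vinyl group faster than it enolises it, so C9 (equatorial, the favoured epimer in any case) keeps its configuration while the ester and the silyl enol ether are inert.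

Step 12
Reactants: 18 methyl (1R,2S,4aR,8aS)-1-ethenyl-5,5,8a-trimethyl-4-(triisopropylsilyloxy)-1,2,4a,5,6,7,8,8a-octahydronaphthalene-2-carboxylate
Product: 20 methyl (1R,2S,4aR,8aS)-1-ethenyl-5,5,8a-trimethyl-4-oxodecahydronaphthalene-2-carboxylate (ester equatorial and trans to the vinyl group), via axial keto ester 19 (not isolated)
Conditions: 2 M HCl, THF, rt; then NaOMe, MeOH, 60 °C
Reagents that add atoms: none
Why: Acid hydrolysis of the silyl enol ether (protonation at the non-stereogenic C7) unveils the C6 ketone, and base-mediated epimerisation through the ester enolate then moves the C8 ester under thermodynamic control from the axial position, where it is 1,3-diaxial to the C10 methyl group, to the equatorial one trans to the C9 vinyl group; C5 should stay trans because the cis-fused decalone would put the quaternary C4 axial on ring B.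

Step 13
Reactants: 20 methyl (1R,2S,4aR,8aS)-1-ethenyl-5,5,8a-trimethyl-4-oxodecahydronaphthalene-2-carboxylate
Product: 22 methyl (1R,2R,4aR,8aS)-1-ethenyl-5,5,8a-trimethyl-4-(trifluoromethylsulfonyloxy)-1,2,4a,5,6,7,8,8a-octahydronaphthalene-2-carboxylate, via potassium enolate 21 (not isolated)
Conditions: KN(SiMe3)2, THF, −78 °C; PhN(SO2CF3)2, −78 → 0 °C
Reagents that add atoms: N-phenylbis(trifluoromethanesulfonimide), O=S(=O)(N(c1ccccc1)S(=O)(=O)C(F)(F)F)C(F)(F)F
Why: Kinetic enolisation by the hindered amide base occurs at the accessible C7 methylene (C5–H is tertiary and flanked by two quaternary carbons, the ester α-proton is far less acidic), and O-sulfonylation of the enolate (enol triflate formation) places the future double bond between C6 and C7.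

Step 14
Reactants: 22 methyl (1R,2R,4aR,8aS)-1-ethenyl-5,5,8a-trimethyl-4-(trifluoromethylsulfonyloxy)-1,2,4a,5,6,7,8,8a-octahydronaphthalene-2-carboxylate
Product: 23 methyl (1R,2S,4aR,8aS)-1-ethenyl-5,5,8a-trimethyl-1,2,4a,5,6,7,8,8a-octahydronaphthalene-2-carboxylate
Conditions: Pd(OAc)2 (5 mol%), PPh3 (10 mol%), n-Bu3N, HCO2H, DMF, 60 °C
Reagents that add atoms: none
Why: Palladium-catalysed formate reduction of the enol triflate (oxidative addition, formate exchange, decarboxylation, reductive elimination) replaces the triflate by hydrogen without moving the C6=C7 double bond or touching a stereocentre.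

Step 15
Reactants: 24 methyl 4-hydroxybut-2-ynoate
Product: 25 methyl (Z)-4-hydroxy-3-iodobut-2-enoate
Conditions: LiI, AcOH, MeCN, 70 °C
Reagents that add atoms: lithium iodide, [Li+].[I-]
Why: Conjugate hydroiodination of the ynoate proceeds by anti addition (iodide at the β-carbon, protonation of the allenolate from the opposite side) and gives the (Z)-β-iodo enoate with iodine cis and the hydroxymethyl group trans to the ester, so no lactone can form.

Step 16
Reactants: 23 methyl (1R,2S,4aR,8aS)-1-ethenyl-5,5,8a-trimethyl-1,2,4a,5,6,7,8,8a-octahydronaphthalene-2-carboxylate; 25 methyl (Z)-4-hydroxy-3-iodobut-2-enoate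
Product: 27 methyl (1R,2S,4aR,8aS)-1-[(3E)-3-(hydroxymethyl)-5-methoxy-5-oxopent-3-en-1-yl]-5,5,8a-trimethyl-1,2,4a,5,6,7,8,8a-octahydronaphthalene-2-carboxylate, via alkylborane 26 (not isolated)
Conditions: 9-BBN-H (1.3 equiv), THF, 0 °C → rt; then K3PO4 (3 M aq.), 25, PdCl2(dppf) (5 mol%; dppf = 1,1'-bis(diphenylphosphino)ferrocene), AsPh3 (10 mol%), DMF, rt
Reagents that add atoms: none
Why: Anti-Markovnikov hydroboration by 9-BBN is selective for the monosubstituted vinyl group over the ring alkene and the esters, and the B-alkyl Suzuki–Miyaura coupling joins C12 to C13 with retention of the iodoalkene geometry, placing the chain cis to the ester as in the target; the hydroxyl group is left free because an acetate next to the alkenylpalladium centre could be lost by β-elimination.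

Step 17
Reactants: 27 methyl (1R,2S,4aR,8aS)-1-[(3E)-3-(hydroxymethyl)-5-methoxy-5-oxopent-3-en-1-yl]-5,5,8a-trimethyl-1,2,4a,5,6,7,8,8a-octahydronaphthalene-2-carboxylate
Product: 28 methyl (1R,2S,4aR,8aS)-1-[(3E)-3-(acetoxymethyl)-5-methoxy-5-oxopent-3-en-1-yl]-5,5,8a-trimethyl-1,2,4a,5,6,7,8,8a-octahydronaphthalene-2-carboxylate (CNP0190145.1)
Conditions: Ac2O, pyridine, 4-(dimethylamino)pyridine (cat.), CH2Cl2, 0 °C
Reagents that add atoms: acetic anhydride, CC(=O)OC(C)=O
Why: Nucleophile-catalysed acylation of the primary allylic alcohol completes the target under conditions too weakly basic to epimerise C8 or to move the C6=C7 double bond into conjugation.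

Compound list
1 | 5-chloropent-1-yne | C#CCCCCl | starting material
2 | dimethyl[(1E)-5-chloro-2-methylpent-1-en-1-yl]alane | C[Al](C)/C=C(\C)CCCCl | intermediate (not isolated)
3 | methyl (E)-6-chloro-3-methylhex-2-enoate | COC(=O)/C=C(\C)CCCCl | intermediate
4 | (E)-6-chloro-3-methylhex-2-en-1-ol | OC/C=C(\C)CCCCl | intermediate
5 | triethyl{[(E)-6-chloro-3-methylhex-2-en-1-yl]oxy}silane | CC[Si](CC)(CC)OC/C=C(\C)CCCCl | intermediate
6 | mesityl oxide (4-methylpent-3-en-2-one) | CC(C)=CC(C)=O | starting material
7 | [(4E)-4-methyl-6-(triethylsilyloxy)hex-4-en-1-yl]magnesium chloride | Cl[Mg]CCC/C(C)=C/CO[Si](CC)(CC)CC | intermediate (not isolated)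
8 | (E)-4,4,8-trimethyl-10-(triethylsilyloxy)dec-8-en-2-one | CC(=O)CC(C)(C)CCC/C(C)=C/CO[Si](CC)(CC)CC | intermediate
9 | methyl glyoxylate | COC(=O)C=O | starting material
10 | lithium (8E)-4,4,8-trimethyl-10-(triethylsilyloxy)deca-1,8-dien-2-olate | [Li]OC(=C)CC(C)(C)CCC/C(C)=C/CO[Si](CC)(CC)CC | intermediate (not isolated)
11 | methyl (10E)-2-hydroxy-6,6,10-trimethyl-4-oxo-12-(triethylsilyloxy)dodec-10-enoate (racemic at C2) | COC(=O)C(O)CC(=O)CC(C)(C)CCC/C(C)=C/CO[Si](CC)(CC)CC | intermediate
12 | methyl (10E)-2-(methylsulfonyloxy)-6,6,10-trimethyl-4-oxo-12-(triethylsilyloxy)dodec-10-enoate | COC(=O)C(OS(C)(=O)=O)CC(=O)CC(C)(C)CCC/C(C)=C/CO[Si](CC)(CC)CC | intermediate (not isolated)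
13 | methyl (2E,10E)-6,6,10-trimethyl-4-oxo-12-(triethylsilyloxy)dodeca-2,10-dienoate | COC(=O)/C=C/C(=O)CC(C)(C)CCC/C(C)=C/CO[Si](CC)(CC)CC | intermediate
14 | methyl (2E,4Z,10E)-6,6,10-trimethyl-12-(triethylsilyloxy)-4-(triisopropylsilyloxy)dodeca-2,4,10-trienoate | COC(=O)/C=C/C(O[Si](C(C)C)(C(C)C)C(C)C)=C/C(C)(C)CCC/C(C)=C/CO[Si](CC)(CC)CC | intermediate
15 | methyl (2E,4Z,10E)-12-hydroxy-6,6,10-trimethyl-4-(triisopropylsilyloxy)dodeca-2,4,10-trienoate | COC(=O)/C=C/C(O[Si](C(C)C)(C(C)C)C(C)C)=C/C(C)(C)CCC/C(C)=C/CO | intermediate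
16 | methyl (2E,4Z,10E)-6,6,10-trimethyl-12-oxo-4-(triisopropylsilyloxy)dodeca-2,4,10-trienoate | COC(=O)/C=C/C(O[Si](C(C)C)(C(C)C)C(C)C)=C/C(C)(C)CCC/C(C)=C/C=O | intermediate (cycloaddition precursor)
17 | methyl (1R,2R,4aR,8aR)-1-formyl-5,5,8a-trimethyl-4-(triisopropylsilyloxy)-1,2,4a,5,6,7,8,8a-octahydronaphthalene-2-carboxylate | O=C[C@@H]1[C@H](C(=O)OC)C=C(O[Si](C(C)C)(C(C)C)C(C)C)[C@@H]2C(C)(C)CCC[C@@]12C | intermediate (cycloadduct)
18 | methyl (1R,2S,4aR,8aS)-1-ethenyl-5,5,8a-trimethyl-4-(triisopropylsilyloxy)-1,2,4a,5,6,7,8,8a-octahydronaphthalene-2-carboxylate | C=C[C@@H]1[C@H](C(=O)OC)C=C(O[Si](C(C)C)(C(C)C)C(C)C)[C@@H]2C(C)(C)CCC[C@@]12C | intermediate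
19 | methyl (1R,2R,4aR,8aS)-1-ethenyl-5,5,8a-trimethyl-4-oxodecahydronaphthalene-2-carboxylate (ester axial) | C=C[C@@H]1[C@H](C(=O)OC)CC(=O)[C@@H]2C(C)(C)CCC[C@@]12C | intermediate (not isolated)
20 | methyl (1R,2S,4aR,8aS)-1-ethenyl-5,5,8a-trimethyl-4-oxodecahydronaphthalene-2-carboxylate (ester equatorial) | C=C[C@@H]1[C@@H](C(=O)OC)CC(=O)[C@@H]2C(C)(C)CCC[C@@]12C | intermediate
21 | potassium C6=C7 enolate of 20 (stereocentres as in 20) | C=C[C@@H]1[C@@H](C(=O)OC)C=C(O[K])[C@@H]2C(C)(C)CCC[C@@]12C | intermediate (not isolated)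
22 | methyl (1R,2R,4aR,8aS)-1-ethenyl-5,5,8a-trimethyl-4-(trifluoromethylsulfonyloxy)-1,2,4a,5,6,7,8,8a-octahydronaphthalene-2-carboxylate | C=C[C@@H]1[C@@H](C(=O)OC)C=C(OS(=O)(=O)C(F)(F)F)[C@@H]2C(C)(C)CCC[C@@]12C | intermediate
23 | methyl (1R,2S,4aR,8aS)-1-ethenyl-5,5,8a-trimethyl-1,2,4a,5,6,7,8,8a-octahydronaphthalene-2-carboxylate | C=C[C@@H]1[C@@H](C(=O)OC)C=C[C@@H]2C(C)(C)CCC[C@@]12C | intermediate
24 | methyl 4-hydroxybut-2-ynoate | COC(=O)C#CCO | starting material
25 | methyl (Z)-4-hydroxy-3-iodobut-2-enoate | COC(=O)/C=C(\I)CO | intermediate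
26 | 9-{2-[(1R,2S,4aR,8aS)-2-(methoxycarbonyl)-5,5,8a-trimethyl-1,2,4a,5,6,7,8,8a-octahydronaphthalen-1-yl]ethyl}-9-borabicyclo[3.3.1]nonane | C(C[C@@H]1[C@@H](C(=O)OC)C=C[C@@H]2C(C)(C)CCC[C@@]12C)B1C2CCCC1CCC2 | intermediate (not isolated)
27 | methyl (1R,2S,4aR,8aS)-1-[(3E)-3-(hydroxymethyl)-5-methoxy-5-oxopent-3-en-1-yl]-5,5,8a-trimethyl-1,2,4a,5,6,7,8,8a-octahydronaphthalene-2-carboxylate | COC(=O)/C=C(\CC[C@@H]1[C@@H](C(=O)OC)C=C[C@@H]2C(C)(C)CCC[C@@]12C)CO | intermediate
28 | methyl (1R,2S,4aR,8aS)-1-[(3E)-3-(acetoxymethyl)-5-methoxy-5-oxopent-3-en-1-yl]-5,5,8a-trimethyl-1,2,4a,5,6,7,8,8a-octahydronaphthalene-2-carboxylate | COC(=O)/C=C(\CC[C@@H]1[C@@H](C(=O)OC)C=C[C@@H]2C(C)(C)CCC[C@@]12C)COC(C)=O | target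

Total step count: 17. Longest linear sequence: 16 (steps 1–14, 16 and 17; step 15 makes the coupling partner).

Steps most likely to fail

Step 10. The strongly acidic boron cation may strip the silyl group from the dienol ether or bind the dienoate carbonyl instead of the hindered β,β-disubstituted enal, so that turnover stalls. The two faces of the enal may also be told apart poorly. The fallback gives up catalyst control. Setting out from 16, the cycloaddition is promoted by an achiral Lewis acid (Me2AlCl, 1.1 equiv, CH2Cl2, −78 → −20 °C), which should still favour the formyl-endo, trans-fused mode and give the racemic cycloadduct F1. Its enantiomers are separated by preparative supercritical-fluid chromatography on a cellulose tris(3,5-dimethylphenylcarbamate) phase, and the (1R,2R,4aR,8aR) enantiomer is 17, where the route is rejoined.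

Step 8. Protonation of the dienol ether may compete with methanolysis of the triethylsilyl ether, so that the enol silyl group is lost together with the primary one. The fallback replaces acid-labile masking of the allylic alcohol by base-labile masking. Setting out from 13, the triethylsilyl group is removed before any enol ether exists (pyridinium p-toluenesulfonate, MeOH, rt) to give hydroxy enone F2. Acetylation (Ac2O, pyridine) gives keto acetate F3, and soft enolisation (i-Pr3SiOTf, Et3N, CH2Cl2, −78 → 0 °C) gives acetoxy dienol silyl ether F4. Mild basic methanolysis (K2CO3, MeOH, 0 °C), to which triisopropylsilyl enol ethers should be inert, then releases the allylic alcohol, and the route is rejoined at 15.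

Step 16. Transmetalation of the β-branched alkylborane may be slow, so that protodeboronation and reduction of the iodoenoate take over, or the free hydroxyl group may interfere with the borane. The fallback makes the same C12–C13 bond from an organozinc reagent. Setting out from 23, hydroboration as in step 16 gives 26, which is oxidised under mild conditions (NaBO3·4H2O, THF/H2O, rt) to primary alcohol F5, used at once to limit lactonisation onto the C8 ester. An Appel reaction (I2, PPh3, imidazole, CH2Cl2, 0 °C) gives primary iodide F6, and zinc insertion (Zn dust, LiCl, THF, 40 °C) gives alkylzinc iodide F7. Negishi coupling with 25 (Pd(OAc)2, 2-dicyclohexylphosphino-2',6'-dimethoxybiphenyl, THF, rt; alkylzinc halides tolerate a free alcohol on the halide partner) leads back to the route at 27.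

Further compounds
F1 | step 10 | racemic methyl (1R*,2R*,4aR*,8aR*)-1-formyl-5,5,8a-trimethyl-4-(triisopropylsilyloxy)-1,2,4a,5,6,7,8,8a-octahydronaphthalene-2-carboxylate | O=C[C@@H]1[C@H](C(=O)OC)C=C(O[Si](C(C)C)(C(C)C)C(C)C)[C@@H]2C(C)(C)CCC[C@@]12C.O=C[C@H]1[C@@H](C(=O)OC)C=C(O[Si](C(C)C)(C(C)C)C(C)C)[C@H]2C(C)(C)CCC[C@]12C
F2 | step 8 | methyl (2E,10E)-12-hydroxy-6,6,10-trimethyl-4-oxododeca-2,10-dienoate | COC(=O)/C=C/C(=O)CC(C)(C)CCC/C(C)=C/CO
F3 | step 8 | methyl (2E,10E)-12-acetoxy-6,6,10-trimethyl-4-oxododeca-2,10-dienoate | COC(=O)/C=C/C(=O)CC(C)(C)CCC/C(C)=C/COC(C)=O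
F4 | step 8 | methyl (2E,4Z,10E)-12-acetoxy-6,6,10-trimethyl-4-(triisopropylsilyloxy)dodeca-2,4,10-trienoate | COC(=O)/C=C/C(O[Si](C(C)C)(C(C)C)C(C)C)=C/C(C)(C)CCC/C(C)=C/COC(C)=O
F5 | step 16 | methyl (1R,2S,4aR,8aS)-1-(2-hydroxyethyl)-5,5,8a-trimethyl-1,2,4a,5,6,7,8,8a-octahydronaphthalene-2-carboxylate | OCC[C@@H]1[C@@H](C(=O)OC)C=C[C@@H]2C(C)(C)CCC[C@@]12C
F6 | step 16 | methyl (1R,2S,4aR,8aS)-1-(2-iodoethyl)-5,5,8a-trimethyl-1,2,4a,5,6,7,8,8a-octahydronaphthalene-2-carboxylate | ICC[C@@H]1[C@@H](C(=O)OC)C=C[C@@H]2C(C)(C)CCC[C@@]12C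
F7 | step 16 | {2-[(1R,2S,4aR,8aS)-2-(methoxycarbonyl)-5,5,8a-trimethyl-1,2,4a,5,6,7,8,8a-octahydronaphthalen-1-yl]ethyl}zinc iodide | I[Zn]CC[C@@H]1[C@@H](C(=O)OC)C=C[C@@H]2C(C)(C)CCC[C@@]12C
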